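**Plan**
- Retrosynthesis: the quinone ring is opened across C1–C2 and C3–C4 into cyclobut-3-ene-1,2-dione (ring atoms C4, C5, C6, C1 with both oxygens) and a terminal alkyne (C2 and C3, whose propargylic CH2 is C1' of the side chain). Then the C1'–alkyne bond, the C8'–C9' bond of the chain (sulfone alkylation) and the ring CH–CH2 bond ([3,3] shift) are cut.
- Enabling feature: in the quinone ring, C5=C6 is an unsubstituted HC=CH lying between the two carbonyl carbons C4 and C1, which is the O=C–CH=CH–C=O array of a four-membered enedione. The remaining pair C2(side chain)=C3(H) is a terminal alkyne, so a 4-alkynyl-4-hydroxycyclobutenone already holds all six ring carbons and both oxygens at the quinone oxidation level.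
- Forward, ring piece: 2,4,4-trimethylcyclohexenone, CBS reduction, sulfonylacetate ester, decarboxylative Claisen rearrangement to the (R)-α-cyclogeranyl sulfone. Chain piece: geranyl bromide, silyl 1,4-enyne, E-selective allylic hydroxylation, bromide.
- The two C10 pieces are joined by sulfone alkylation, then desulfonylated and desilylated to the C22 enyne. Its acetylide adds to the cyclobutenedione, and the four-membered ring is expanded thermally to the six-membered quinone ring in the last step.
- Stereochemistry: the single stereocentre is set by the catalyst-controlled CBS reduction and relayed from oxygen to carbon by the suprafacial [3,3] shift. Both E alkenes come from geranyl bromide and the E-selective allylic oxidation.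

Key step: step 10

Assumption: cyclobut-3-ene-1,2-dione, a known and isolable but polymerisation-prone solid, is taken as a purchasable specialty reagent and is sublimed directly before use.

**Step 1**
Reactants: 1 2,4,4-trimethylcyclohex-2-en-1-one
Product: 2 (1S)-2,4,4-trimethylcyclohex-2-en-1-ol
Conditions: (R)-2-methyl-CBS-oxazaborolidine [(3aR)-1-methyl-3,3-diphenyltetrahydro-1H,3H-pyrrolo[1,2-c][1,3,2]oxazaborole] (10 mol%), BH3·SMe2 (0.7 equiv), THF, −20 °C; MeOH, then aqueous work-up
Reagents that add atoms: none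
Why: Corey–Bakshi–Shibata reduction, in which the oxazaborolidine binds borane and the carbonyl oxygen anti to the larger 2-methylalkenyl arm, so hydride is delivered 1,2 to one face and the (R)-catalyst should give the (S)-carbinol, the only stereochemical information brought in from outside.

**Step 2**
Reactants: 2 (1S)-2,4,4-trimethylcyclohex-2-en-1-ol; 3 2-[(4-methylphenyl)sulfonyl]acetic acid
Product: 4 (1S)-2,4,4-trimethylcyclohex-2-en-1-yl 2-[(4-methylphenyl)sulfonyl]acetate
Conditions: N,N'-diisopropylcarbodiimide, 4-(dimethylamino)pyridine (5 mol%), CH2Cl2, 0 °C to rt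
Reagents that add atoms: none
Why: Steglich esterification with carbodiimide activation leaves the C–O bond of the carbinol, and therefore its configuration, untouched and installs the sulfonylacetate that the rearrangement needs.

**Step 3**
Reactants: 4 (1S)-2,4,4-trimethylcyclohex-2-en-1-yl 2-[(4-methylphenyl)sulfonyl]acetate
Product: 7 1-methyl-4-({[(1R)-2,6,6-trimethylcyclohex-2-en-1-yl]methyl}sulfonyl)benzene, via silyl ketene acetal 5 (not isolated), via trimethylsilyl ester 6 (not isolated)
Conditions: N,O-bis(trimethylsilyl)acetamide (0.2 equiv), KOAc (0.1 equiv), toluene, 110 °C (microwave, 150 °C, if slow)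
Reagents that add atoms: none
Why: Decarboxylative Ireland–Claisen rearrangement, in which the acidic sulfonylacetate is converted into silyl ketene acetal 5, whose suprafacial [3,3] shift forms the C–C bond at the ring carbon next to the quaternary centre on the face that carried oxygen (1,3-chirality transfer, S carbinol to R ring carbon) and moves the double bond into the 2,3-position, after which silyl ester 6 loses CO2 to leave the sulfone.

**Step 4**
Reactants: 8 (2E)-1-bromo-3,7-dimethylocta-2,6-diene (geranyl bromide); 9 ethynyltrimethylsilane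
Product: 11 [(4E)-5,9-dimethyldeca-4,8-dien-1-yn-1-yl]trimethylsilane, via alkynylmagnesium bromide 10 (not isolated)
Conditions: 9, EtMgBr, THF, 0 to 40 °C; then CuCl (5 mol%), 8, THF, rt to 50 °C
Reagents that add atoms: none
Why: Copper-catalysed SN2 coupling of an alkynyl Grignard reagent with a primary allylic bromide, which for this prenyl-type terminus should go at the unhindered CH2 and keep the E double bond, giving the skipped enyne with the alkyne masked as its silane.

**Step 5**
Reactants: 11 [(4E)-5,9-dimethyldeca-4,8-dien-1-yn-1-yl]trimethylsilane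
Product: 12 (2E,6E)-2,6-dimethyl-10-(trimethylsilyl)deca-2,6-dien-9-yn-1-ol
Conditions: SeO2 (0.3 equiv), t-BuOOH (2.5 equiv, in decane), CH2Cl2, 0 °C to rt, stopped at partial conversion
Reagents that add atoms: selenium dioxide O=[Se]=O (oxygen carrier); tert-butyl hydroperoxide CC(C)(C)OO (terminal oxidant)
Why: Selenium dioxide allylic oxidation (ene reaction then [2,3] shift) should attack the more electron-rich and less hindered terminal trisubstituted alkene and, by the usual rule, the methyl group trans to the chain, giving the E allylic alcohol, while the hydroperoxide keeps selenium catalytic and limits over-oxidation.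

**Step 6**
Reactants: 12 (2E,6E)-2,6-dimethyl-10-(trimethylsilyl)deca-2,6-dien-9-yn-1-ol
Product: 13 [(4E,8E)-10-bromo-5,9-dimethyldeca-4,8-dien-1-yn-1-yl]trimethylsilane
Conditions: CBr4, PPh3, CH2Cl2, −20 to 0 °C; used without storage
Reagents that add atoms: carbon tetrabromide BrC(Br)(Br)Br
Why: Appel reaction, in which bromide displaces the alkoxyphosphonium group by SN2 at the primary allylic carbon at low temperature, without allylic transposition or loss of the E geometry.

**Step 7**
Reactants: 7 1-methyl-4-({[(1R)-2,6,6-trimethylcyclohex-2-en-1-yl]methyl}sulfonyl)benzene; 13 [(4E,8E)-10-bromo-5,9-dimethyldeca-4,8-dien-1-yn-1-yl]trimethylsilane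
Product: 15 1-methyl-4-{[(3E,7E)-3,7-dimethyl-1-[(1R)-2,6,6-trimethylcyclohex-2-en-1-yl]-11-(trimethylsilyl)undeca-3,7-dien-10-yn-1-yl]sulfonyl}benzene (both epimers at the sulfonyl carbon), via lithiated sulfone 14 (not isolated)
Conditions: n-BuLi (1.0 equiv), THF, −78 °C; then 13, THF, −78 to −20 °C
Reagents that add atoms: none
Why: Alkylation of an α-sulfonyl carbanion with a primary allylic bromide (the sulfone fragment coupling of terpenoid synthesis) joins the two C10 pieces by SN2 at CH2; the ring stereocentre is β to the carbanion and cannot epimerise, and the new sulfonyl-bearing centre is of no consequence because it is removed in step 8.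

**Step 8**
Reactants: 15 1-methyl-4-{[(3E,7E)-3,7-dimethyl-1-[(1R)-2,6,6-trimethylcyclohex-2-en-1-yl]-11-(trimethylsilyl)undeca-3,7-dien-10-yn-1-yl]sulfonyl}benzene
Product: 16 (6R)-6-[(3E,7E)-3,7-dimethylundeca-3,7-dien-10-yn-1-yl]-1,5,5-trimethylcyclohex-1-ene
Conditions: sodium amalgam (6% Na in Hg, excess), MeOH–THF (1:1), −20 °C to rt
Reagents that add atoms: none
Why: Reductive desulfonylation by single-electron transfer from sodium amalgam cleaves the alkyl C–S bond to C–H, and the methoxide formed in the same flask removes the alkynyl silyl group by attack at silicon, so the terminal alkyne is released in one operation while the isolated alkenes and the alkyne are not reduced.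

**Step 9**
Reactants: 16 (6R)-6-[(3E,7E)-3,7-dimethylundeca-3,7-dien-10-yn-1-yl]-1,5,5-trimethylcyclohex-1-ene; 17 cyclobut-3-ene-1,2-dione
Product: 19 4-hydroxy-4-[(4E,8E)-5,9-dimethyl-11-[(1R)-2,6,6-trimethylcyclohex-2-en-1-yl]undeca-4,8-dien-1-yn-1-yl]cyclobut-2-en-1-one (both epimers at C4), via lithium acetylide 18 (not isolated)
Conditions: 16, n-BuLi (1.0 equiv), THF, −78 °C; cannulated into 17 (1.5 equiv), THF, −78 °C; aq. NH4Cl at −78 °C; used promptly
Reagents that add atoms: none
Why: 1,2-Addition of a lithium acetylide to one carbonyl of a cyclobutenedione, the standard entry to 4-alkynyl-4-hydroxycyclobutenones; inverse addition at low temperature to an excess of the symmetrical dione should suppress double addition, and the new carbinol centre is lost in step 10.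

**Step 10**
Reactants: 19 4-hydroxy-4-[(4E,8E)-5,9-dimethyl-11-[(1R)-2,6,6-trimethylcyclohex-2-en-1-yl]undeca-4,8-dien-1-yn-1-yl]cyclobut-2-en-1-one
Product: 22 2-[(2E,6E)-3,7-dimethyl-9-[(1R)-2,6,6-trimethylcyclohex-2-en-1-yl]nona-2,6-dien-1-yl]cyclohexa-2,5-diene-1,4-dione, via alkynylvinylketene 20 (not isolated), via aryl phenoxyl diradical 21 (not isolated)
Conditions: degassed p-xylene (0.005 M), 138 °C, argon, 30–60 min
Reagents that add atoms: none
Why: On heating, the cyclobutenone C1–C4 bond opens in a conrotatory four-electron electrocyclic reaction in which the 4-hydroxy group rotates outward, so the alkynyl group ends up cis to the new ketene in 20. The ketene carbon then bonds to the distal alkyne carbon in a six-membered (6-endo-dig) cycloaromatising closure to the σ,π-diradical 21, and transfer of the hydroxyl hydrogen to the neighbouring aryl radical carbon gives the 1,4-benzoquinone directly, with no oxidant and no by-product; this is the Moore rearrangement of 4-alkynyl-4-hydroxycyclobutenones, the closest known reaction type. The four carbons of 17 become C1, C4, C5 and C6 and the two alkyne carbons become C2 and C3, so the side chain can only sit on the carbon next to a carbonyl and no regioisomer is possible. No stereocentre is formed, and the (R) centre and both E alkenes lie outside the reacting π system. The step needs six- over five-membered closure, which the plain propargylic CH2 on the alkyne terminus should favour because it offers no radical-stabilising group, and it needs the internal hydrogen transfer to outrun intermolecular radical reactions, which high dilution in degassed solvent should secure.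

**Compound list**
1 | 2,4,4-trimethylcyclohex-2-en-1-one | CC1=CC(C)(C)CCC1=O | starting material
2 | (1S)-2,4,4-trimethylcyclohex-2-en-1-ol | O[C@H]1CCC(C)(C)C=C1C | intermediate
3 | 2-[(4-methylphenyl)sulfonyl]acetic acid | Cc1ccc(cc1)S(=O)(=O)CC(=O)O | starting material
4 | (1S)-2,4,4-trimethylcyclohex-2-en-1-yl 2-[(4-methylphenyl)sulfonyl]acetate | Cc1ccc(cc1)S(=O)(=O)CC(=O)O[C@H]1CCC(C)(C)C=C1C | intermediate
5 | 1-methyl-4-({2-[(trimethylsilyl)oxy]-2-{[(1S)-2,4,4-trimethylcyclohex-2-en-1-yl]oxy}ethenyl}sulfonyl)benzene (silyl ketene acetal, not isolated) | Cc1ccc(cc1)S(=O)(=O)C=C(O[Si](C)(C)C)O[C@H]1CCC(C)(C)C=C1C | intermediate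
6 | trimethylsilyl 2-[(4-methylphenyl)sulfonyl]-2-[(1R)-2,6,6-trimethylcyclohex-2-en-1-yl]acetate (both epimers at C2, not isolated) | CC1=CCCC(C)(C)[C@H]1C(C(=O)O[Si](C)(C)C)S(=O)(=O)c1ccc(C)cc1 | intermediate
7 | 1-methyl-4-({[(1R)-2,6,6-trimethylcyclohex-2-en-1-yl]methyl}sulfonyl)benzene | CC1=CCCC(C)(C)[C@H]1CS(=O)(=O)c1ccc(C)cc1 | intermediate
8 | (2E)-1-bromo-3,7-dimethylocta-2,6-diene (geranyl bromide) | CC(C)=CCC/C(C)=C/CBr | starting material
9 | ethynyltrimethylsilane | C#C[Si](C)(C)C | starting material
10 | bromo[(trimethylsilyl)ethynyl]magnesium (not isolated) | C[Si](C)(C)C#C[Mg]Br | intermediate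
11 | [(4E)-5,9-dimethyldeca-4,8-dien-1-yn-1-yl]trimethylsilane | CC(C)=CCC/C(C)=C/CC#C[Si](C)(C)C | intermediate
12 | (2E,6E)-2,6-dimethyl-10-(trimethylsilyl)deca-2,6-dien-9-yn-1-ol | OC/C(C)=C/CC/C(C)=C/CC#C[Si](C)(C)C | intermediate
13 | [(4E,8E)-10-bromo-5,9-dimethyldeca-4,8-dien-1-yn-1-yl]trimethylsilane | BrC/C(C)=C/CC/C(C)=C/CC#C[Si](C)(C)C | intermediate
14 | {[(4-methylphenyl)sulfonyl][(1R)-2,6,6-trimethylcyclohex-2-en-1-yl]methyl}lithium (not isolated) | CC1=CCCC(C)(C)[C@H]1C([Li])S(=O)(=O)c1ccc(C)cc1 | intermediate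
15 | 1-methyl-4-{[(3E,7E)-3,7-dimethyl-1-[(1R)-2,6,6-trimethylcyclohex-2-en-1-yl]-11-(trimethylsilyl)undeca-3,7-dien-10-yn-1-yl]sulfonyl}benzene (both epimers at the sulfonyl carbon) | CC1=CCCC(C)(C)[C@H]1C(C/C(C)=C/CC/C(C)=C/CC#C[Si](C)(C)C)S(=O)(=O)c1ccc(C)cc1 | intermediate
16 | (6R)-6-[(3E,7E)-3,7-dimethylundeca-3,7-dien-10-yn-1-yl]-1,5,5-trimethylcyclohex-1-ene | CC1=CCCC(C)(C)[C@H]1CC/C(C)=C/CC/C(C)=C/CC#C | intermediate
17 | cyclobut-3-ene-1,2-dione | O=C1C=CC1=O | starting material
18 | [(4E,8E)-5,9-dimethyl-11-[(1R)-2,6,6-trimethylcyclohex-2-en-1-yl]undeca-4,8-dien-1-yn-1-yl]lithium (not isolated) | CC1=CCCC(C)(C)[C@H]1CC/C(C)=C/CC/C(C)=C/CC#C[Li] | intermediate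
19 | 4-hydroxy-4-[(4E,8E)-5,9-dimethyl-11-[(1R)-2,6,6-trimethylcyclohex-2-en-1-yl]undeca-4,8-dien-1-yn-1-yl]cyclobut-2-en-1-one (both epimers at C4) | CC1=CCCC(C)(C)[C@H]1CC/C(C)=C/CC/C(C)=C/CC#CC1(O)C=CC1=O | intermediate
20 | (3E,8E,12E)-4-hydroxy-9,13-dimethyl-15-[(1R)-2,6,6-trimethylcyclohex-2-en-1-yl]pentadeca-1,3,8,12-tetraen-5-yn-1-one (alkynylvinylketene, not isolated) | CC1=CCCC(C)(C)[C@H]1CC/C(C)=C/CC/C(C)=C/CC#C/C(O)=C\C=C=O | intermediate
21 | 4-hydroxy-2-[(2E,6E)-3,7-dimethyl-9-[(1R)-2,6,6-trimethylcyclohex-2-en-1-yl]nona-2,6-dien-1-yl]phenoxyl carrying a second unpaired electron on ring carbon C3 (diradical, not isolated) | CC1=CCCC(C)(C)[C@H]1CC/C(C)=C/CC/C(C)=C/Cc1[c]c(O)ccc1[O] | intermediate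
22 | 2-[(2E,6E)-3,7-dimethyl-9-[(1R)-2,6,6-trimethylcyclohex-2-en-1-yl]nona-2,6-dien-1-yl]cyclohexa-2,5-diene-1,4-dione | CC1=CCCC(C)(C)[C@H]1CC/C(C)=C/CC/C(C)=C/CC1=CC(=O)C=CC1=O | target

**Step count**
Total: 10 steps. Longest linear sequence: 7 steps (1, 2, 3, 7, 8, 9, 10; the branch 4, 5, 6, 7, 8, 9, 10 is equally long).

**Steps most likely to fail**

Step 9. The unsubstituted enedione may oligomerise under the basic conditions, or the remaining carbonyl may take up a second acetylide before the mono-adduct is quenched. The fallback sets out from alkyne 16 and avoids the four-membered dione altogether. Alkyne 16 would be warmed in THF at 50 °C with freshly prepared pentacarbonyl(1-methoxyprop-2-en-1-ylidene)chromium F1, (OC)5Cr=C(OMe)CH=CH2, made from Cr(CO)6, vinyllithium and Me3OBF4. This Dötz benzannulation (alkyne insertion, CO insertion, electrocyclic closure) places the alkyne substituent ortho to the new hydroxyl and, after work-up in air, should give 2-[(2E,6E)-3,7-dimethyl-9-[(1R)-2,6,6-trimethylcyclohex-2-en-1-yl]nona-2,6-dien-1-yl]-4-methoxyphenol F2. Oxidative demethylation of F2 with (NH4)2Ce(NO3)6 in MeCN–H2O at 0 °C comes back to the route at 22.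

Step 10. The ketene may close onto the proximal alkyne carbon to give a five-membered ring, or the diradical may react intermolecularly (coupling, hydrogen abstraction from the allylic chain) instead of taking up the hydroxyl hydrogen. The fallback sets out from alkyne 16 and replaces the diradical closure by a purely pericyclic one. Hydrozirconation with Cp2Zr(H)Cl in THF and iodinolysis would give (6R)-6-[(3E,7E,10E)-11-iodo-3,7-dimethylundeca-3,7,10-trien-1-yl]-1,5,5-trimethylcyclohex-1-ene F3. Lithium–iodine exchange with t-BuLi in Et2O at −78 °C would give the alkenyllithium F4, which is added to 17 at −78 °C to give 4-hydroxy-4-[(1E,4E,8E)-5,9-dimethyl-11-[(1R)-2,6,6-trimethylcyclohex-2-en-1-yl]undeca-1,4,8-trien-1-yl]cyclobut-2-en-1-one F5. Heating F5 in toluene (ring opening, six-electron electrocyclic closure, enolisation) should give 2-[(2E,6E)-3,7-dimethyl-9-[(1R)-2,6,6-trimethylcyclohex-2-en-1-yl]nona-2,6-dien-1-yl]benzene-1,4-diol F6. Oxidation of F6 with Ag2O in Et2O comes back to the route at 22.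

Step 3. The [3,3] shift has to form a bond at the ring carbon flanked by the quaternary centre and may be slow, so that elimination of the allylic ester to a diene or decarboxylation without rearrangement takes over. The fallback sets out from alcohol 2 and uses a [2,3] shift instead. O-Alkylation of 2 with KH and Bu3SnCH2I in THF would give tributyl({[(1S)-2,4,4-trimethylcyclohex-2-en-1-yl]oxy}methyl)stannane F7. Tin–lithium exchange with n-BuLi at −78 °C gives the α-alkoxymethyllithium F8, whose suprafacial Still–Wittig rearrangement should give [(1R)-2,6,6-trimethylcyclohex-2-en-1-yl]methanol F9 with the same sense of chirality transfer. Treatment of F9 with bis(4-methylphenyl) disulfide and n-Bu3P in pyridine would give 1-methyl-4-({[(1R)-2,6,6-trimethylcyclohex-2-en-1-yl]methyl}sulfanyl)benzene F10. Oxidation of F10 at sulfur with H2O2 and catalytic (NH4)6Mo7O24 in EtOH comes back to the route at 7.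

**Further compounds**
F1 | step 9 | pentacarbonyl(1-methoxyprop-2-en-1-ylidene)chromium | COC(C=C)=[Cr](=C=O)(=C=O)(=C=O)(=C=O)=C=O
F2 | step 9 | 2-[(2E,6E)-3,7-dimethyl-9-[(1R)-2,6,6-trimethylcyclohex-2-en-1-yl]nona-2,6-dien-1-yl]-4-methoxyphenol | CC1=CCCC(C)(C)[C@H]1CC/C(C)=C/CC/C(C)=C/Cc1cc(OC)ccc1O
F3 | step 10 | (6R)-6-[(3E,7E,10E)-11-iodo-3,7-dimethylundeca-3,7,10-trien-1-yl]-1,5,5-trimethylcyclohex-1-ene | CC1=CCCC(C)(C)[C@H]1CC/C(C)=C/CC/C(C)=C/C/C=C/I
F4 | step 10 | [(1E,4E,8E)-5,9-dimethyl-11-[(1R)-2,6,6-trimethylcyclohex-2-en-1-yl]undeca-1,4,8-trien-1-yl]lithium | CC1=CCCC(C)(C)[C@H]1CC/C(C)=C/CC/C(C)=C/C/C=C/[Li]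
F5 | step 10 | 4-hydroxy-4-[(1E,4E,8E)-5,9-dimethyl-11-[(1R)-2,6,6-trimethylcyclohex-2-en-1-yl]undeca-1,4,8-trien-1-yl]cyclobut-2-en-1-one | CC1=CCCC(C)(C)[C@H]1CC/C(C)=C/CC/C(C)=C/C/C=C/C1(O)C=CC1=O
F6 | step 10 | 2-[(2E,6E)-3,7-dimethyl-9-[(1R)-2,6,6-trimethylcyclohex-2-en-1-yl]nona-2,6-dien-1-yl]benzene-1,4-diol | CC1=CCCC(C)(C)[C@H]1CC/C(C)=C/CC/C(C)=C/Cc1cc(O)ccc1O
F7 | step 3 | tributyl({[(1S)-2,4,4-trimethylcyclohex-2-en-1-yl]oxy}methyl)stannane | CCCC[Sn](CCCC)(CCCC)CO[C@H]1CCC(C)(C)C=C1C
F8 | step 3 | ({[(1S)-2,4,4-trimethylcyclohex-2-en-1-yl]oxy}methyl)lithium | [Li]CO[C@H]1CCC(C)(C)C=C1C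
F9 | step 3 | [(1R)-2,6,6-trimethylcyclohex-2-en-1-yl]methanol | CC1=CCCC(C)(C)[C@H]1CO
F10 | step 3 | 1-methyl-4-({[(1R)-2,6,6-trimethylcyclohex-2-en-1-yl]methyl}sulfanyl)benzene | CC1=CCCC(C)(C)[C@H]1CSc1ccc(C)cc1
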